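**Retrosynthetic overview**

- Broussoflavonol G has no stereocentre. The strategy rests on one feature: each C-prenyl carbon stands in a [3,3] relation to a phenolic oxygen. C8 of ring A is para to O5, C2' of ring B is para to O5', and C3' of ring B is ortho to O4'.
- The last disconnections are the two MOM ethers on O3 and O7. Before that, all three aryl C–CH2 bonds are disconnected at once to a quercetin triether (O5 prenyl, O5' prenyl, O4' 1,1-dimethylallyl) that should rearrange by five [3,3] shifts in one flask.
- The triether comes from a flavonol whose O4' carries a tertiary propargyl ether, semi-hydrogenated last. Ring C is closed at O1–C2, with entry of the 3-OH, by Algar–Flynn–Oyamada oxidation of a chalcone.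
- The chalcone is the aldol product of a ring A ketone (from 2,4,6-trihydroxyacetophenone) and a ring B aldehyde (from 3,4-dihydroxybenzaldehyde). Rings A and B are bought, and ring C is the only ring formed.

Key step: step 10

Assumption: atoms are numbered as in the target flavonol (ring B carries O4', O5', C2', C3'), prenyl means 3-methylbut-2-enyl, MOM means methoxymethyl, Eu(fod)3 is europium tris(6,6,7,7,8,8,8-heptafluoro-2,2-dimethyl-3,5-octanedionate), and in step 10 the ring A relay is written before the ring B relay although their order does not change the product.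

**Route**

Step 1
Reactants: 1 2,4,6-trihydroxyacetophenone
Product: 2 2,6-dihydroxy-4-(methoxymethoxy)acetophenone
Conditions: MOMCl (1.0 equiv), iPr2NEt, THF, 0 °C
Reagents that add atoms: chloromethyl methyl ether, COCCl
Why: Williamson-type MOM protection should go first to the 4-OH, which is para to the acetyl group, the most acidic hydroxyl and not hydrogen-bonded to the carbonyl, and one equivalent of reagent in the cold keeps the bis-ether low.

Step 2
Reactants: 2 2,6-dihydroxy-4-(methoxymethoxy)acetophenone; 3 prenyl bromide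
Product: 4 2-hydroxy-4-(methoxymethoxy)-6-(prenyloxy)acetophenone
Conditions: K2CO3 (1.1 equiv), acetone, reflux
Reagents that add atoms: none
Why: Williamson etherification of one of the two equivalent ortho hydroxyls should stop at the mono-ether because the remaining hydroxyl is then locked in a chelate with the carbonyl, and carbonate in acetone favours O- over C-prenylation.

Step 3
Reactants: 5 2-methylbut-3-yn-2-ol
Product: 6 methyl 2-methylbut-3-yn-2-yl carbonate
Conditions: ClCO2Me, pyridine, DMAP (cat.), CH2Cl2, 0 °C to rt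
Reagents that add atoms: methyl chloroformate, COC(=O)Cl
Why: acylation of the tertiary propargylic alcohol under nucleophilic catalysis should give the carbonate, which is the leaving group needed for copper-catalysed propargylic substitution.

Step 4
Reactants: 7 3,4-dihydroxybenzaldehyde; 6 methyl 2-methylbut-3-yn-2-yl carbonate
Product: 8 3-hydroxy-4-(2-methylbut-3-yn-2-yloxy)benzaldehyde
Conditions: CuCl2·2H2O (1 mol%), DBU (1.1 equiv), MeCN, −5 to 0 °C, N2
Reagents that add atoms: none
Why: in this copper-catalysed propargylic etherification the copper acetylide of 6 ionises to a copper allenylidene that is captured at its tertiary carbon by a phenoxide, and one equivalent of DBU should deprotonate mainly the 4-OH, which is para to the formyl group and the more acidic of the two.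

Step 5
Reactants: 8 3-hydroxy-4-(2-methylbut-3-yn-2-yloxy)benzaldehyde; 3 prenyl bromide
Product: 9 4-(2-methylbut-3-yn-2-yloxy)-3-(prenyloxy)benzaldehyde
Conditions: K2CO3, DMF, rt
Reagents that add atoms: none
Why: Williamson etherification of the only remaining phenol should be clean, since the aldehyde, the tertiary propargyl ether and the terminal alkyne are inert to carbonate at room temperature.

Step 6
Reactants: 4 2-hydroxy-4-(methoxymethoxy)-6-(prenyloxy)acetophenone; 9 4-(2-methylbut-3-yn-2-yloxy)-3-(prenyloxy)benzaldehyde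
Product: 10 (E)-1-[2-hydroxy-4-(methoxymethoxy)-6-(prenyloxy)phenyl]-3-[4-(2-methylbut-3-yn-2-yloxy)-3-(prenyloxy)phenyl]prop-2-en-1-one
Conditions: KOH, EtOH/H2O, rt
Reagents that add atoms: none
Why: Claisen–Schmidt aldol condensation of the methyl ketone enolate with the non-enolisable aldehyde should dehydrate under the basic conditions to the conjugated E-enone, and the ethers, the MOM acetal and the alkyne all tolerate aqueous base.

Step 7
Reactants: 10 the (E)-chalcone
Product: 11 3-hydroxy-7-(methoxymethoxy)-2-[4-(2-methylbut-3-yn-2-yloxy)-3-(prenyloxy)phenyl]-5-(prenyloxy)chromen-4-one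
Conditions: 30% H2O2, aq NaOH, MeOH/THF, 0 °C
Reagents that add atoms: hydrogen peroxide, OO
Why: in the Algar–Flynn–Oyamada reaction hydroperoxide anion epoxidises the enone, the 2'-phenoxide opens the epoxide at the benzylic carbon to close ring C at O1–C2, and the dihydroflavonol is oxidised on to the flavonol, while the nucleophilic oxidant leaves the prenyl olefins and the alkyne alone and the low temperature holds back the five-membered closure to the aurone.

Step 8
Reactants: 11 the 3-hydroxyflavone
Product: 12 3,7-bis(methoxymethoxy)-2-[4-(2-methylbut-3-yn-2-yloxy)-3-(prenyloxy)phenyl]-5-(prenyloxy)chromen-4-one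
Conditions: MOMCl, iPr2NEt, CH2Cl2, 0 °C to rt
Reagents that add atoms: chloromethyl methyl ether, COCCl
Why: MOM protection of the acidic enolic 3-OH, the only free hydroxyl, should be clean and removes a competing phenol before the rearrangement.

Step 9
Reactants: 12 the 3,7-bis-MOM alkyne
Product: 13 3,7-bis(methoxymethoxy)-2-[4-(2-methylbut-3-en-2-yloxy)-3-(prenyloxy)phenyl]-5-(prenyloxy)chromen-4-one
Conditions: H2 (1 atm), Pd/CaCO3 poisoned with Pb(OAc)2, quinoline, EtOAc, 0 °C
Reagents that add atoms: none
Why: Lindlar semi-hydrogenation should reduce the terminal alkyne to the vinyl group much faster than it touches the trisubstituted prenyl olefins or the chromone double bond, and the thermally labile tertiary allyl ether is kept cold and used at once.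

Step 10
Reactants: 13 the quercetin triether
Product: 18 3,7-bis-O-(methoxymethyl)broussoflavonol G, via 4'-phenol 14 (not isolated), via ring A dienone 15 (not isolated), via 8-prenyl 5-phenol 16 (not isolated), via ring B dienone 17 (not isolated)
Conditions: NaHCO3, PhCl, 95 °C, Ar; then Eu(fod)3 (10 mol%), 85 to 110 °C
Reagents that add atoms: none
Why: Proposed new method: five [3,3] shifts should run in one flask, first the 1,1-dimethylallyl group from O4' to C3' (its only free ortho carbon, with allylic inversion to a normal prenyl group and enolisation to 14), then, with europium held between O5 and the C4 carbonyl, the O5 prenyl group to C6 (dienone 15) and by Cope shift on to C8 (enolising to the chelated phenol 16), and last the O5' prenyl group to C6' (dienone 17) and by Cope shift across C1'=C2' to C2' (enolising to 18). The closest known reaction types are the Eu(fod)3-promoted para-Claisen–Cope rearrangement of 5-O-prenyl flavonoids to 8-prenyl flavonoids and the ortho-Claisen rearrangement of aryl 1,1-dimethylallyl ethers to ortho-prenyl phenols; the relay in ring B and the combination of all three in one pot are new. No ring is closed and no stereocentre remains, the sp3 carbons of 15 and 17 being transient. The selectivity needed is that each relay runs on to the para carbon and does not stop by enolisation at the ortho 1,1-dimethylallyl phenol, and that each ether has one terminus only. The substrate secures this because the second ortho carbon of each ring B ether carries oxygen, O3 and O7 are capped, and the quaternary CMe2 group of 15 and 17 is compressed between two flanking substituents, so that in the aprotic, buffered medium the intramolecular Cope shift should outrun enolisation.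

Step 11
Reactants: 18 3,7-bis-O-(methoxymethyl)broussoflavonol G
Product: 19 broussoflavonol G
Conditions: 1 M HCl, MeOH, 40 °C
Reagents that add atoms: none
Why: acid-catalysed acetal exchange with methanol should remove both MOM groups, and dilute acid, mild temperature and a short reaction time are chosen so that the ortho-prenyl phenols (7-OH beside C8, 4'-OH beside C3') do not close to chromans.

**Compound list**

1 | 2,4,6-trihydroxyacetophenone | CC(=O)c1c(O)cc(O)cc1O | starting material
2 | 2,6-dihydroxy-4-(methoxymethoxy)acetophenone | CC(=O)c1c(O)cc(OCOC)cc1O | intermediate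
3 | prenyl bromide (1-bromo-3-methylbut-2-ene) | CC(C)=CCBr | starting material
4 | 2-hydroxy-4-(methoxymethoxy)-6-(prenyloxy)acetophenone | CC(=O)c1c(O)cc(OCOC)cc1OCC=C(C)C | intermediate
5 | 2-methylbut-3-yn-2-ol | CC(C)(O)C#C | starting material
6 | methyl 2-methylbut-3-yn-2-yl carbonate | COC(=O)OC(C)(C)C#C | intermediate
7 | 3,4-dihydroxybenzaldehyde | O=Cc1ccc(O)c(O)c1 | starting material
8 | 3-hydroxy-4-(2-methylbut-3-yn-2-yloxy)benzaldehyde | O=Cc1ccc(OC(C)(C)C#C)c(O)c1 | intermediate
9 | 4-(2-methylbut-3-yn-2-yloxy)-3-(prenyloxy)benzaldehyde | O=Cc1ccc(OC(C)(C)C#C)c(OCC=C(C)C)c1 | intermediate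
10 | (E)-1-[2-hydroxy-4-(methoxymethoxy)-6-(prenyloxy)phenyl]-3-[4-(2-methylbut-3-yn-2-yloxy)-3-(prenyloxy)phenyl]prop-2-en-1-one | O=C(/C=C/c1ccc(OC(C)(C)C#C)c(OCC=C(C)C)c1)c1c(O)cc(OCOC)cc1OCC=C(C)C | intermediate
11 | 3-hydroxy-7-(methoxymethoxy)-2-[4-(2-methylbut-3-yn-2-yloxy)-3-(prenyloxy)phenyl]-5-(prenyloxy)chromen-4-one | O=c1c(O)c(-c2ccc(OC(C)(C)C#C)c(OCC=C(C)C)c2)oc2cc(OCOC)cc(OCC=C(C)C)c12 | intermediate
12 | 3,7-bis(methoxymethoxy)-2-[4-(2-methylbut-3-yn-2-yloxy)-3-(prenyloxy)phenyl]-5-(prenyloxy)chromen-4-one | O=c1c(OCOC)c(-c2ccc(OC(C)(C)C#C)c(OCC=C(C)C)c2)oc2cc(OCOC)cc(OCC=C(C)C)c12 | intermediate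
13 | 3,7-bis(methoxymethoxy)-2-[4-(2-methylbut-3-en-2-yloxy)-3-(prenyloxy)phenyl]-5-(prenyloxy)chromen-4-one | O=c1c(OCOC)c(-c2ccc(OC(C)(C)C=C)c(OCC=C(C)C)c2)oc2cc(OCOC)cc(OCC=C(C)C)c12 | intermediate
14 | 2-[4-hydroxy-3-prenyl-5-(prenyloxy)phenyl]-3,7-bis(methoxymethoxy)-5-(prenyloxy)chromen-4-one | O=c1c(OCOC)c(-c2cc(CC=C(C)C)c(O)c(OCC=C(C)C)c2)oc2cc(OCOC)cc(OCC=C(C)C)c12 | intermediate
15 | 2-[4-hydroxy-3-prenyl-5-(prenyloxy)phenyl]-3,7-bis(methoxymethoxy)-6-(2-methylbut-3-en-2-yl)-6H-chromene-4,5-dione (racemic at C6, transient) | O=C1C(OCOC)=C(c3cc(CC=C(C)C)c(O)c(OCC=C(C)C)c3)OC2=C1C(=O)C(C(C)(C)C=C)C(OCOC)=C2 | intermediate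
16 | 5-hydroxy-2-[4-hydroxy-3-prenyl-5-(prenyloxy)phenyl]-3,7-bis(methoxymethoxy)-8-prenylchromen-4-one | O=c1c(OCOC)c(-c2cc(CC=C(C)C)c(O)c(OCC=C(C)C)c2)oc2c(CC=C(C)C)c(OCOC)cc(O)c12 | intermediate
17 | 5-hydroxy-2-[4-hydroxy-6-(2-methylbut-3-en-2-yl)-5-oxo-3-prenylcyclohexa-1,3-dien-1-yl]-3,7-bis(methoxymethoxy)-8-prenylchromen-4-one (racemic at C6', transient) | O=c1c(OCOC)c(C3=CC(CC=C(C)C)=C(O)C(=O)C3C(C)(C)C=C)oc2c(CC=C(C)C)c(OCOC)cc(O)c12 | intermediate
18 | 3,7-bis-O-(methoxymethyl)broussoflavonol G: 2-(4,5-dihydroxy-2,3-diprenylphenyl)-5-hydroxy-3,7-bis(methoxymethoxy)-8-prenylchromen-4-one | CC(C)=CCc1c(-c2oc3c(CC=C(C)C)c(OCOC)cc(O)c3c(=O)c2OCOC)cc(O)c(O)c1CC=C(C)C | intermediate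
19 | broussoflavonol G: 2-(4,5-dihydroxy-2,3-diprenylphenyl)-3,5,7-trihydroxy-8-prenylchromen-4-one | CC(C)=CCc1c(-c2oc3c(CC=C(C)C)c(O)cc(O)c3c(=O)c2O)cc(O)c(O)c1CC=C(C)C | target

**Totals**

Total step count: 11. Longest linear sequence: 9 steps (5 to 6 to 8 to 9 to 10 to 11 to 12 to 13 to 18 to 19, steps 3 to 11).

**Steps most likely to fail**

1. Step 10 (Proposed new method). The ring B relay may halt after its first shift, the C6' dienone 17 enolising to the ortho 1,1-dimethylallyl phenol faster than it undergoes the Cope shift. The tertiary ether may also ionise and lose isoprene before it rearranges, or the freed 4'-phenol may add across the neighbouring prenyl olefin under the Lewis acid. The fallback uses known chemistry only, sets out from acetophenone 4 and rejoins the route at target 19. Both ring B prenyl groups are made as C–C bonds by cross-coupling before the flavonol is built, so that only the precedented ring A relay is left. Commercial 5-bromovanillin F1 is brominated para to the methoxy group (Br2, Fe cat., AcOH) to 5,6-dibromovanillin F2. Demethylation with BBr3 (CH2Cl2, −78 °C to rt) gives 2,3-dibromo-4,5-dihydroxybenzaldehyde F3, and MOMCl with iPr2NEt gives 2,3-dibromo-4,5-bis(methoxymethoxy)benzaldehyde F4. A double Stille coupling with tributyl(3-methylbut-2-enyl)stannane (Pd(PPh3)4, DMF, 100 °C) should then give 4,5-bis(methoxymethoxy)-2,3-diprenylbenzaldehyde F5. Claisen–Schmidt condensation of F5 with 4 (KOH, EtOH) should give the 2'-hydroxychalcone F6. Algar–Flynn–Oyamada oxidation gives the flavonol F7, and MOMCl gives the 3-O-MOM ether F8. The europium-promoted para-Claisen–Cope rearrangement of the single 5-O-prenyl ether (Eu(fod)3, NaHCO3, PhCl, 85 °C) should give 3,7,4',5'-tetrakis-O-(methoxymethyl)broussoflavonol G F9. Dilute HCl in MeOH then releases 19.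

2. Step 7. The 6'-alkoxy group twists the carbonyl out of the plane of ring A, so the phenoxide may open the epoxide at the α-carbon and close the five-membered aurone ring in place of ring C. Epoxidation of the phenoxide-deactivated enone may also be too slow to keep pace with peroxide decomposition. The fallback sets out from chalcone 10 and rejoins the route at flavonol 11. Epoxidation and ring closure are separated, and the ring is closed under mild acid, where only the benzylic carbon is attacked. The 2'-OH of 10 is silylated (TIPSCl, imidazole, DMF) to the 2'-O-triisopropylsilyl chalcone F10. The now non-ionised enone is epoxidised under Weitz–Scheffer conditions (t-BuOOH, DBU, CH2Cl2, 0 °C) to the trans-epoxy ketone F11. The silyl group is removed with Bu4NF buffered with AcOH to the 2'-hydroxy epoxide F12. Catalytic pyridinium p-toluenesulfonate in CH2Cl2 should then close F12 by six-membered opening at the benzylic carbon to the trans-dihydroflavonol F13. Cold alkaline H2O2, the second stage of the Algar–Flynn–Oyamada sequence, dehydrogenates F13 to 11.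

3. Step 4. The free catechol may bind to or be oxidised by the divalent copper salt so that catalysis stalls, or the carbonate may alkylate the 3-OH or both hydroxyls. The fallback sets out from prenyl bromide 3 and alkynol 5 and rejoins the route at aldehyde 9. The aryl–oxygen bond is made by nucleophilic aromatic substitution in place of propargylic substitution, so that the position of the tertiary ether is fixed by a fluorine atom. Commercial 4-fluoro-3-hydroxybenzaldehyde F14 is O-prenylated with 3 (K2CO3, DMF, rt) to 4-fluoro-3-(prenyloxy)benzaldehyde F15. The potassium alkoxide of 5 (KN(SiMe3)2, one equivalent, THF/DMF, 0 °C to rt) should then displace the fluoride para to the formyl group and give 9 directly.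

**Further compounds**

F1 | step 10 | 5-bromovanillin, 3-bromo-4-hydroxy-5-methoxybenzaldehyde (bought) | COc1cc(C=O)cc(Br)c1O
F2 | step 10 | 5,6-dibromovanillin, 2,3-dibromo-4-hydroxy-5-methoxybenzaldehyde | COc1cc(C=O)c(Br)c(Br)c1O
F3 | step 10 | 2,3-dibromo-4,5-dihydroxybenzaldehyde | O=Cc1cc(O)c(O)c(Br)c1Br
F4 | step 10 | 2,3-dibromo-4,5-bis(methoxymethoxy)benzaldehyde | O=Cc1cc(OCOC)c(OCOC)c(Br)c1Br
F5 | step 10 | 4,5-bis(methoxymethoxy)-2,3-diprenylbenzaldehyde | O=Cc1cc(OCOC)c(OCOC)c(CC=C(C)C)c1CC=C(C)C
F6 | step 10 | (E)-3-[4,5-bis(methoxymethoxy)-2,3-diprenylphenyl]-1-[2-hydroxy-4-(methoxymethoxy)-6-(prenyloxy)phenyl]prop-2-en-1-one | O=C(/C=C/c1cc(OCOC)c(OCOC)c(CC=C(C)C)c1CC=C(C)C)c1c(O)cc(OCOC)cc1OCC=C(C)C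
F7 | step 10 | 2-[4,5-bis(methoxymethoxy)-2,3-diprenylphenyl]-3-hydroxy-7-(methoxymethoxy)-5-(prenyloxy)chromen-4-one | O=c1c(O)c(-c2cc(OCOC)c(OCOC)c(CC=C(C)C)c2CC=C(C)C)oc2cc(OCOC)cc(OCC=C(C)C)c12
F8 | step 10 | 2-[4,5-bis(methoxymethoxy)-2,3-diprenylphenyl]-3,7-bis(methoxymethoxy)-5-(prenyloxy)chromen-4-one | O=c1c(OCOC)c(-c2cc(OCOC)c(OCOC)c(CC=C(C)C)c2CC=C(C)C)oc2cc(OCOC)cc(OCC=C(C)C)c12
F9 | step 10 | 3,7,4',5'-tetrakis-O-(methoxymethyl)broussoflavonol G | O=c1c(OCOC)c(-c2cc(OCOC)c(OCOC)c(CC=C(C)C)c2CC=C(C)C)oc2c(CC=C(C)C)c(OCOC)cc(O)c12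
F10 | step 7 | 2'-O-triisopropylsilyl ether of chalcone 10 | O=C(/C=C/c1ccc(OC(C)(C)C#C)c(OCC=C(C)C)c1)c1c(O[Si](C(C)C)(C(C)C)C(C)C)cc(OCOC)cc1OCC=C(C)C
F11 | step 7 | trans-α,β-epoxy ketone of F10 (racemic, one enantiomer drawn) | O=C([C@@H]1O[C@H]1c1ccc(OC(C)(C)C#C)c(OCC=C(C)C)c1)c1c(O[Si](C(C)C)(C(C)C)C(C)C)cc(OCOC)cc1OCC=C(C)C
F12 | step 7 | 2'-hydroxy trans-α,β-epoxy ketone (racemic, one enantiomer drawn) | O=C([C@@H]1O[C@H]1c1ccc(OC(C)(C)C#C)c(OCC=C(C)C)c1)c1c(O)cc(OCOC)cc1OCC=C(C)C
F13 | step 7 | trans-3-hydroxy-7-(methoxymethoxy)-2-[4-(2-methylbut-3-yn-2-yloxy)-3-(prenyloxy)phenyl]-5-(prenyloxy)chroman-4-one (racemic, one enantiomer drawn) | CC(C)=CCOc1cc(ccc1OC(C)(C)C#C)[C@@H]2[C@H](C(=O)c3c(OCC=C(C)C)cc(OCOC)cc3O2)O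
F14 | step 4 | 4-fluoro-3-hydroxybenzaldehyde (bought) | O=Cc1ccc(F)c(O)c1
F15 | step 4 | 4-fluoro-3-(prenyloxy)benzaldehyde | O=Cc1ccc(F)c(OCC=C(C)C)c1
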